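**Assumption:** the code is taken to mean exactly the given SMILES, i.e. (1R,3Z,7Z,9R,10S)-9-hydroxy-3,7-dimethyl-10-(propan-2-yl)cyclodeca-3,7-dien-1-yl 4-hydroxy-3-methoxybenzoate. Germacrane locants are used as shorthand: C6 = free carbinol, C7 = isopropyl carbon, C8 = ester carbinol, olefins C1=C10 and C4=C5 (target 6R,7S,8R, both ring olefins Z).

## Retrosynthetic overview

1. Ester and C6 carbinol together: Evans–Tishchenko reduction of the macrocyclic β-hydroxy enone with O-silyl vanillin (hydride from the hemiacetal on O8 sets C6 1,3-anti; the aldehyde becomes the vanillate).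
2. Ten-membered ring (the only ring formed; the arene comes from vanillin): Nozaki–Hiyama–Kishi closure of C5–C6 from a (Z)-vinyl iodide aldehyde, then oxidation to the enone.
3. C9–C10: (Z)-alkenyllithium of the west diene (both olefins already Z) opens the east terminal epoxide (C7, C8 already set).
4. East epoxide: ketoreductase dynamic reductive kinetic resolution of a racemic α-isopropyl β-keto ester made from ethyl isovalerate and benzyloxyacetyl chloride.
5. West iodide: anti-carbomagnesiation of propargyl alcohol (C4=C5), silicon mask on C5, iodo-ylide Wittig (C1=C10).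

## Route

**Step 1**
Reactants: 1 ethyl 3-methylbutanoate; 2 (benzyloxy)acetyl chloride
Product: 4 ethyl 4-(benzyloxy)-3-oxo-2-(propan-2-yl)butanoate (racemic), via lithium enolate 3 (not isolated)
Conditions: LiN(i-Pr)2 (2.1 equiv), 1 (2.1 equiv), THF, −78 °C; then 2 (1.0 equiv), −78 → 0 °C; aq. NH4Cl
Reagents that add atoms: none
Why: Crossed Claisen C-acylation of a preformed ester enolate by an acid chloride, the second enolate equivalent taking up the acidic product proton; the new α-centre is racemic and labile, as the next step requires.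

**Step 2**
Reactants: 4 ethyl 4-(benzyloxy)-3-oxo-2-(propan-2-yl)butanoate
Product: 5 ethyl (2R,3S)-4-(benzyloxy)-3-hydroxy-2-(propan-2-yl)butanoate
Conditions: ketoreductase (anti-selective hit from an NADPH-dependent panel), NADP+ (cat.), i-PrOH (10 vol %), KH2PO4/K2HPO4 buffer pH 7.5, 30 °C
Reagents that add atoms: none
Why: Ketoreductase-catalysed dynamic reductive kinetic resolution: the α-centre epimerises through the enol at pH 7.5 while the enzyme reduces only the (2R)-ketone from one face, setting C7 and C8 (anti) in one catalytic step, with i-PrOH recycling NADPH.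

**Step 3**
Reactants: 5 ethyl (2R,3S)-4-(benzyloxy)-3-hydroxy-2-(propan-2-yl)butanoate
Product: 6 (2S,3S)-4-(benzyloxy)-2-(propan-2-yl)butane-1,3-diol
Conditions: LiAlH4, THF, 0 °C → rt
Reagents that add atoms: none
Why: Hydride reduction of the ester to the primary alcohol; neither stereocentre is touched (the descriptor at C2 changes only by the sequence rule).

**Step 4**
Reactants: 6 (2S,3S)-4-(benzyloxy)-2-(propan-2-yl)butane-1,3-diol
Product: 7 (2S,3S)-1-(benzyloxy)-3-{[(tert-butyldimethylsilyl)oxy]methyl}-4-methylpentan-2-ol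
Conditions: TBSCl (1.05 equiv), imidazole, CH2Cl2, −10 → 0 °C
Reagents that add atoms: tert-butyldimethylsilyl chloride, CC(C)(C)[Si](C)(C)Cl
Why: Selective silylation of the primary hydroxyl over the hindered secondary one.

**Step 5**
Reactants: 7 (2S,3S)-1-(benzyloxy)-3-{[(tert-butyldimethylsilyl)oxy]methyl}-4-methylpentan-2-ol
Product: 8 (2S,3S)-3-{[(tert-butyldimethylsilyl)oxy]methyl}-4-methylpentane-1,2-diol
Conditions: H2 (1 atm), 10% Pd/C, EtOAc, rt
Reagents that add atoms: none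
Why: Hydrogenolysis of the benzyl ether; the silyl ether is stable in EtOAc.

**Step 6**
Reactants: 8 (2S,3S)-3-{[(tert-butyldimethylsilyl)oxy]methyl}-4-methylpentane-1,2-diol
Product: 9 (2S,3S)-3-{[(tert-butyldimethylsilyl)oxy]methyl}-2-hydroxy-4-methylpentyl 4-methylbenzenesulfonate
Conditions: TsCl (1.05 equiv), Et3N, Bu2SnO (2 mol %), CH2Cl2, 0 °C → rt
Reagents that add atoms: 4-methylbenzenesulfonyl chloride, Cc1ccc(cc1)S(Cl)(=O)=O
Why: Tin-acetal-catalysed sulfonylation of a 1,2-diol is selective for the primary hydroxyl.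

**Step 7**
Reactants: 9 (2S,3S)-3-{[(tert-butyldimethylsilyl)oxy]methyl}-2-hydroxy-4-methylpentyl 4-methylbenzenesulfonate
Product: 10 tert-butyldimethyl{(2S)-3-methyl-2-[(2S)-oxiran-2-yl]butoxy}silane
Conditions: K2CO3, MeOH, 0 °C → rt
Reagents that add atoms: none
Why: Intramolecular Williamson closure (3-exo-tet) at the primary carbon gives the terminal epoxide with retention at C8.

**Step 8**
Reactants: 11 prop-2-yn-1-ol
Product: 13 (2Z)-3-iodo-2-methylprop-2-en-1-ol, via chelated alkenylmagnesium alkoxide 12 (not isolated)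
Conditions: MeMgBr (2.5 equiv), CuI (10 mol %), THF, −10 °C → rt; then I2, −78 → 0 °C
Reagents that add atoms: methylmagnesium bromide, C[Mg]Br; iodine, II
Why: Copper-catalysed anti-carbomagnesiation directed by the magnesium alkoxide puts magnesium cis to CH2O in a five-membered chelate, and iodinolysis with retention fixes the Z geometry of the future C4=C5 olefin.

**Step 9**
Reactants: 13 (2Z)-3-iodo-2-methylprop-2-en-1-ol
Product: 14 {[(2Z)-3-iodo-2-methylprop-2-en-1-yl]oxy}trimethylsilane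
Conditions: TMSCl, Et3N, Et2O, 0 °C
Reagents that add atoms: chlorotrimethylsilane, C[Si](C)(C)Cl
Why: Simple O-silylation that loads the silicon needed for the next step.

**Step 10**
Reactants: 14 {[(2Z)-3-iodo-2-methylprop-2-en-1-yl]oxy}trimethylsilane
Product: 16 (2Z)-2-methyl-3-(trimethylsilyl)prop-2-en-1-ol, via silyloxy alkenyllithium 15 (not isolated)
Conditions: t-BuLi (2.1 equiv), THF/pentane, −78 °C → rt; H2O
Reagents that add atoms: none
Why: Iodine–lithium exchange with retention followed by 1,4 O→C silyl migration (retro-Brook rearrangement), possible only because lithium and CH2OSi are cis and driven by alkoxide formation; C5 is now masked as a vinylsilane.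

**Step 11**
Reactants: 16 (2Z)-2-methyl-3-(trimethylsilyl)prop-2-en-1-ol
Product: 17 [(1Z)-3-bromo-2-methylprop-1-en-1-yl]trimethylsilane
Conditions: CBr4, PPh3, CH2Cl2, 0 °C
Reagents that add atoms: tetrabromomethane, BrC(Br)(Br)Br
Why: Appel bromination of a primary allylic alcohol under neutral conditions, with no change of olefin geometry.

**Step 12**
Reactants: 17 [(1Z)-3-bromo-2-methylprop-1-en-1-yl]trimethylsilane; 18 acetonitrile
Product: 20 (4Z)-4-methyl-5-(trimethylsilyl)pent-4-enenitrile, via cyanomethyllithium 19 (not isolated)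
Conditions: n-BuLi, 18 (3 equiv), THF, −78 °C; then 17, −78 → −20 °C
Reagents that add atoms: none
Why: SN2 alkylation of lithioacetonitrile by the primary allylic bromide (the classical two-carbon terpenoid homologation); excess anion suppresses dialkylation.

**Step 13**
Reactants: 20 (4Z)-4-methyl-5-(trimethylsilyl)pent-4-enenitrile
Product: 21 (4Z)-4-methyl-5-(trimethylsilyl)pent-4-enal
Conditions: i-Bu2AlH (1.1 equiv), CH2Cl2, −78 °C; then H2O, aq. potassium sodium tartrate, rt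
Reagents that add atoms: water, O
Why: Partial reduction of the nitrile stops at the N-aluminio aldimine, which cannot be reduced further at −78 °C; hydrolysis on aqueous work-up gives the aldehyde, whose oxygen comes from water while the nitrogen leaves as ammonia.

**Step 14**
Reactants: 22 ethyltriphenylphosphonium iodide; 21 (4Z)-4-methyl-5-(trimethylsilyl)pent-4-enal
Product: 26 [(1Z,5Z)-6-iodo-2-methylhepta-1,5-dien-1-yl]trimethylsilane, via ethylidene ylide 23 (not isolated), via iodoethylphosphonium iodide 24 (not isolated), via iodoethylidene ylide 25 (not isolated)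
Conditions: 22, n-BuLi, THF, rt; I2, −78 °C; NaN(SiMe3)2, −78 → −20 °C; then 21, −78 °C → rt
Reagents that add atoms: iodine, II
Why: Wittig olefination with a non-stabilised α-iodo ylide (Stork–Zhao type) is kinetically Z-selective, placing iodine cis to the chain and so fixing the geometry of the future C1=C10 olefin.

**Step 15**
Reactants: 26 [(1Z,5Z)-6-iodo-2-methylhepta-1,5-dien-1-yl]trimethylsilane; 10 tert-butyldimethyl{(2S)-3-methyl-2-[(2S)-oxiran-2-yl]butoxy}silane
Product: 28 (2S,3R,5Z,9Z)-1-[(tert-butyldimethylsilyl)oxy]-5,9-dimethyl-2-(propan-2-yl)-10-(trimethylsilyl)deca-5,9-dien-3-ol, via alkenyllithium 27 (not isolated)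
Conditions: t-BuLi (2.0 equiv per 26), Et2O, −78 °C; then 10, BF3·OEt2, −78 °C
Reagents that add atoms: none
Why: Iodine–lithium exchange with retention, then BF3-promoted SN2 opening of the epoxide at its unhindered terminal carbon forms C9–C10; C8 is not touched and the vinylsilane is inert to t-BuLi.

**Step 16**
Reactants: 28 (2S,3R,5Z,9Z)-1-[(tert-butyldimethylsilyl)oxy]-5,9-dimethyl-2-(propan-2-yl)-10-(trimethylsilyl)deca-5,9-dien-3-ol
Product: 29 (2S,3R,5Z,9Z)-1,3-bis[(tert-butyldimethylsilyl)oxy]-5,9-dimethyl-2-(propan-2-yl)-10-(trimethylsilyl)deca-5,9-diene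
Conditions: TBSOTf, 2,6-lutidine, CH2Cl2, −78 → 0 °C
Reagents that add atoms: tert-butyldimethylsilyl trifluoromethanesulfonate, CC(C)(C)[Si](C)(C)OS(=O)(=O)C(F)(F)F
Why: The silyl triflate silylates the hindered secondary C8 hydroxyl, so no free hydroxyl can take part in the iodination that follows.

**Step 17**
Reactants: 29 (2S,3R,5Z,9Z)-1,3-bis[(tert-butyldimethylsilyl)oxy]-5,9-dimethyl-2-(propan-2-yl)-10-(trimethylsilyl)deca-5,9-diene
Product: 30 (2S,3R,5Z,9Z)-1,3-bis[(tert-butyldimethylsilyl)oxy]-10-iodo-5,9-dimethyl-2-(propan-2-yl)deca-5,9-diene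
Conditions: NIS, 2,6-lutidine, (CF3)2CHOH, 0 °C, 10 min
Reagents that add atoms: N-iodosuccinimide, O=C1CCC(=O)N1I
Why: Ipso-iododesilylation of the vinylsilane through the β-silyl cation proceeds with retention in hexafluoroisopropanol and is faster than attack on the unactivated trisubstituted olefin.

**Step 18**
Reactants: 30 (2S,3R,5Z,9Z)-1,3-bis[(tert-butyldimethylsilyl)oxy]-10-iodo-5,9-dimethyl-2-(propan-2-yl)deca-5,9-diene
Product: 31 (2S,3R,5Z,9Z)-3-[(tert-butyldimethylsilyl)oxy]-10-iodo-5,9-dimethyl-2-(propan-2-yl)deca-5,9-dien-1-ol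
Conditions: HF·pyridine, pyridine, THF, 0 °C
Reagents that add atoms: none
Why: Buffered HF cleaves the primary silyl ether much faster than the hindered secondary one.

**Step 19**
Reactants: 31 (2S,3R,5Z,9Z)-3-[(tert-butyldimethylsilyl)oxy]-10-iodo-5,9-dimethyl-2-(propan-2-yl)deca-5,9-dien-1-ol
Product: 32 (2R,3R,5Z,9Z)-3-[(tert-butyldimethylsilyl)oxy]-10-iodo-5,9-dimethyl-2-(propan-2-yl)deca-5,9-dienal
Conditions: Dess–Martin periodinane, CH2Cl2, 0 °C → rt
Reagents that add atoms: none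
Why: Dess–Martin oxidation is base-free, so the α-branched β-silyloxy aldehyde neither epimerises at C7 nor eliminates; it is used at once.

**Step 20**
Reactants: 32 (2R,3R,5Z,9Z)-3-[(tert-butyldimethylsilyl)oxy]-10-iodo-5,9-dimethyl-2-(propan-2-yl)deca-5,9-dienal
Product: 33 (2Z,6Z,9R,10S)-9-[(tert-butyldimethylsilyl)oxy]-3,7-dimethyl-10-(propan-2-yl)cyclodeca-2,6-dien-1-ol as a mixture of C1 epimers
Conditions: CrCl2 (10 equiv), NiCl2 (2 mol %), DMSO/THF, 0.002 M, rt
Reagents that add atoms: none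
Why: Nozaki–Hiyama–Kishi macrocyclisation (nickel-catalysed C–I insertion, transfer to trivalent chromium, addition to the aldehyde) closes C5–C6 with retention of olefin geometry, helped by the two Z olefins holding the chain ends close; C6 forms as an epimer mixture that the next step erases.

**Step 21**
Reactants: 33 (2Z,6Z,9R,10S)-9-[(tert-butyldimethylsilyl)oxy]-3,7-dimethyl-10-(propan-2-yl)cyclodeca-2,6-dien-1-ol (C1 epimers)
Product: 34 (2Z,6Z,9R,10R)-9-[(tert-butyldimethylsilyl)oxy]-3,7-dimethyl-10-(propan-2-yl)cyclodeca-2,6-dien-1-one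
Conditions: Dess–Martin periodinane, CH2Cl2, rt
Reagents that add atoms: none
Why: Oxidation of the allylic alcohol converts both epimers into one enone under neutral conditions that leave C7 (now α to the ketone) intact.

**Step 22**
Reactants: 34 (2Z,6Z,9R,10R)-9-[(tert-butyldimethylsilyl)oxy]-3,7-dimethyl-10-(propan-2-yl)cyclodeca-2,6-dien-1-one
Product: 35 (2Z,6Z,9R,10R)-9-hydroxy-3,7-dimethyl-10-(propan-2-yl)cyclodeca-2,6-dien-1-one
Conditions: HF·pyridine, pyridine, THF, 0 °C → rt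
Reagents that add atoms: none
Why: Fluoride-driven desilylation under weakly acidic, buffered conditions frees the C8 hydroxyl without retro-aldol, epimerisation or transannular oxa-Michael addition.

**Step 23**
Reactants: 36 4-hydroxy-3-methoxybenzaldehyde (vanillin)
Product: 37 4-[(tert-butyldimethylsilyl)oxy]-3-methoxybenzaldehyde
Conditions: TBSCl, imidazole, DMF, rt
Reagents that add atoms: tert-butyldimethylsilyl chloride, CC(C)(C)[Si](C)(C)Cl
Why: Silylation masks the phenol so that it cannot bind the samarium catalyst in the next step.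

**Step 24**
Reactants: 35 (2Z,6Z,9R,10R)-9-hydroxy-3,7-dimethyl-10-(propan-2-yl)cyclodeca-2,6-dien-1-one; 37 4-[(tert-butyldimethylsilyl)oxy]-3-methoxybenzaldehyde
Product: 38 (1R,3Z,7Z,9R,10S)-9-hydroxy-3,7-dimethyl-10-(propan-2-yl)cyclodeca-3,7-dien-1-yl 4-[(tert-butyldimethylsilyl)oxy]-3-methoxybenzoate
Conditions: 37 (6 equiv), SmI2 (30 mol %, premixed with 37), THF, −10 °C
Reagents that add atoms: none
Why: Evans–Tishchenko reduction: the samarium-bound hemiacetal of 37 on O8 delivers hydride through a six-membered chair to the C6 carbonyl (1,2-reduction only), giving the 1,3-anti (6R) alcohol whatever the α-substituent, while the aldehyde carbon becomes the ester on O8.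

**Step 25**
Reactants: 38 (1R,3Z,7Z,9R,10S)-9-hydroxy-3,7-dimethyl-10-(propan-2-yl)cyclodeca-3,7-dien-1-yl 4-[(tert-butyldimethylsilyl)oxy]-3-methoxybenzoate
Product: 39 (1R,3Z,7Z,9R,10S)-9-hydroxy-3,7-dimethyl-10-(propan-2-yl)cyclodeca-3,7-dien-1-yl 4-hydroxy-3-methoxybenzoate
Conditions: Bu4NF, AcOH (1:1), THF, 0 °C
Reagents that add atoms: none
Why: Aryl silyl ethers are cleaved by fluoride within minutes, and the acetic acid buffer prevents 1,3-acyl migration or ester cleavage.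

## Compound list

1 | ethyl 3-methylbutanoate | CCOC(=O)CC(C)C | starting material
2 | (benzyloxy)acetyl chloride | O=C(Cl)COCc1ccccc1 | starting material
3 | lithium (1Z)-1-ethoxy-3-methylbut-1-en-1-olate (isopropyl cis to OEt) | CCO/C(O[Li])=C\C(C)C | intermediate
4 | ethyl 4-(benzyloxy)-3-oxo-2-(propan-2-yl)butanoate (racemic) | CCOC(=O)C(C(C)C)C(=O)COCc1ccccc1 | intermediate
5 | ethyl (2R,3S)-4-(benzyloxy)-3-hydroxy-2-(propan-2-yl)butanoate | CCOC(=O)[C@H](C(C)C)[C@H](O)COCc1ccccc1 | intermediate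
6 | (2S,3S)-4-(benzyloxy)-2-(propan-2-yl)butane-1,3-diol | OC[C@H](C(C)C)[C@H](O)COCc1ccccc1 | intermediate
7 | (2S,3S)-1-(benzyloxy)-3-{[(tert-butyldimethylsilyl)oxy]methyl}-4-methylpentan-2-ol | CC(C)(C)[Si](C)(C)OC[C@H](C(C)C)[C@H](O)COCc1ccccc1 | intermediate
8 | (2S,3S)-3-{[(tert-butyldimethylsilyl)oxy]methyl}-4-methylpentane-1,2-diol | CC(C)(C)[Si](C)(C)OC[C@H](C(C)C)[C@H](O)CO | intermediate
9 | (2S,3S)-3-{[(tert-butyldimethylsilyl)oxy]methyl}-2-hydroxy-4-methylpentyl 4-methylbenzenesulfonate | CC(C)(C)[Si](C)(C)OC[C@H](C(C)C)[C@H](O)COS(=O)(=O)c1ccc(C)cc1 | intermediate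
10 | tert-butyldimethyl{(2S)-3-methyl-2-[(2S)-oxiran-2-yl]butoxy}silane | CC(C)(C)[Si](C)(C)OC[C@H](C(C)C)[C@H]1CO1 | intermediate
11 | prop-2-yn-1-ol | C#CCO | starting material
12 | bromomagnesium (2Z)-3-(bromomagnesio)-2-methylprop-2-en-1-olate | Br[Mg]OC/C(C)=C\[Mg]Br | intermediate
13 | (2Z)-3-iodo-2-methylprop-2-en-1-ol | OC/C(C)=C\I | intermediate
14 | {[(2Z)-3-iodo-2-methylprop-2-en-1-yl]oxy}trimethylsilane | C[Si](C)(C)OC/C(C)=C\I | intermediate
15 | {[(2Z)-3-lithio-2-methylprop-2-en-1-yl]oxy}trimethylsilane | C[Si](C)(C)OC/C(C)=C\[Li] | intermediate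
16 | (2Z)-2-methyl-3-(trimethylsilyl)prop-2-en-1-ol | OC/C(C)=C\[Si](C)(C)C | intermediate
17 | [(1Z)-3-bromo-2-methylprop-1-en-1-yl]trimethylsilane | BrC/C(C)=C\[Si](C)(C)C | intermediate
18 | acetonitrile | CC#N | starting material
19 | (cyanomethyl)lithium | [Li]CC#N | intermediate
20 | (4Z)-4-methyl-5-(trimethylsilyl)pent-4-enenitrile | N#CCC/C(C)=C\[Si](C)(C)C | intermediate
21 | (4Z)-4-methyl-5-(trimethylsilyl)pent-4-enal | O=CCC/C(C)=C\[Si](C)(C)C | intermediate
22 | ethyltriphenylphosphonium iodide | CC[P+](c1ccccc1)(c1ccccc1)c1ccccc1.[I-] | starting material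
23 | ethylidenetriphenylphosphorane | CC=P(c1ccccc1)(c1ccccc1)c1ccccc1 | intermediate
24 | (1-iodoethyl)triphenylphosphonium iodide | CC(I)[P+](c1ccccc1)(c1ccccc1)c1ccccc1.[I-] | intermediate
25 | (1-iodoethylidene)triphenylphosphorane | CC(I)=P(c1ccccc1)(c1ccccc1)c1ccccc1 | intermediate
26 | [(1Z,5Z)-6-iodo-2-methylhepta-1,5-dien-1-yl]trimethylsilane | C[Si](C)(C)/C=C(C)\CC/C=C(C)\I | intermediate
27 | [(1Z,5E)-6-lithio-2-methylhepta-1,5-dien-1-yl]trimethylsilane (lithium cis to the chain, same geometry as 26; E only by the sequence rule) | C[Si](C)(C)/C=C(C)\CC/C=C(C)\[Li] | intermediate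
28 | (2S,3R,5Z,9Z)-1-[(tert-butyldimethylsilyl)oxy]-5,9-dimethyl-2-(propan-2-yl)-10-(trimethylsilyl)deca-5,9-dien-3-ol | CC(C)(C)[Si](C)(C)OC[C@H](C(C)C)[C@H](O)C/C(C)=C\CC/C(C)=C\[Si](C)(C)C | intermediate
29 | (2S,3R,5Z,9Z)-1,3-bis[(tert-butyldimethylsilyl)oxy]-5,9-dimethyl-2-(propan-2-yl)-10-(trimethylsilyl)deca-5,9-diene | CC(C)(C)[Si](C)(C)OC[C@H](C(C)C)[C@H](O[Si](C)(C)C(C)(C)C)C/C(C)=C\CC/C(C)=C\[Si](C)(C)C | intermediate
30 | (2S,3R,5Z,9Z)-1,3-bis[(tert-butyldimethylsilyl)oxy]-10-iodo-5,9-dimethyl-2-(propan-2-yl)deca-5,9-diene | CC(C)(C)[Si](C)(C)OC[C@H](C(C)C)[C@H](O[Si](C)(C)C(C)(C)C)C/C(C)=C\CC/C(C)=C\I | intermediate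
31 | (2S,3R,5Z,9Z)-3-[(tert-butyldimethylsilyl)oxy]-10-iodo-5,9-dimethyl-2-(propan-2-yl)deca-5,9-dien-1-ol | OC[C@H](C(C)C)[C@H](O[Si](C)(C)C(C)(C)C)C/C(C)=C\CC/C(C)=C\I | intermediate
32 | (2R,3R,5Z,9Z)-3-[(tert-butyldimethylsilyl)oxy]-10-iodo-5,9-dimethyl-2-(propan-2-yl)deca-5,9-dienal | O=C[C@H](C(C)C)[C@H](O[Si](C)(C)C(C)(C)C)C/C(C)=C\CC/C(C)=C\I | intermediate
33 | (2Z,6Z,9R,10S)-9-[(tert-butyldimethylsilyl)oxy]-3,7-dimethyl-10-(propan-2-yl)cyclodeca-2,6-dien-1-ol (both C1 epimers) | CC(C)(C)[Si](C)(C)O[C@@H]1C/C(C)=C\CC/C(C)=C\C(O)[C@@H]1C(C)C | intermediate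
34 | (2Z,6Z,9R,10R)-9-[(tert-butyldimethylsilyl)oxy]-3,7-dimethyl-10-(propan-2-yl)cyclodeca-2,6-dien-1-one | CC(C)(C)[Si](C)(C)O[C@@H]1C/C(C)=C\CC/C(C)=C\C(=O)[C@@H]1C(C)C | intermediate
35 | (2Z,6Z,9R,10R)-9-hydroxy-3,7-dimethyl-10-(propan-2-yl)cyclodeca-2,6-dien-1-one | O[C@@H]1C/C(C)=C\CC/C(C)=C\C(=O)[C@@H]1C(C)C | intermediate
36 | 4-hydroxy-3-methoxybenzaldehyde (vanillin) | COc1cc(C=O)ccc1O | starting material
37 | 4-[(tert-butyldimethylsilyl)oxy]-3-methoxybenzaldehyde | COc1cc(C=O)ccc1O[Si](C)(C)C(C)(C)C | intermediate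
38 | (1R,3Z,7Z,9R,10S)-9-hydroxy-3,7-dimethyl-10-(propan-2-yl)cyclodeca-3,7-dien-1-yl 4-[(tert-butyldimethylsilyl)oxy]-3-methoxybenzoate | COc1cc(C(=O)O[C@@H]2C/C(C)=C\CC/C(C)=C\[C@@H](O)[C@@H]2C(C)C)ccc1O[Si](C)(C)C(C)(C)C | intermediate
39 | (1R,3Z,7Z,9R,10S)-9-hydroxy-3,7-dimethyl-10-(propan-2-yl)cyclodeca-3,7-dien-1-yl 4-hydroxy-3-methoxybenzoate | COc1cc(C(=O)O[C@@H]2C/C(C)=C\CC/C(C)=C\[C@@H](O)[C@@H]2C(C)C)ccc1O | target

## Step count and risks

Total steps: 25. Longest linear sequence: 17 steps (steps 1–7, 15–22, 24, 25; the west branch, steps 8–14, 15–22, 24, 25, is equally long).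

**Step 14 (iodo-ylide olefination).** This Wittig variant often gives modest yield and an imperfect Z/E ratio. The fallback sets out from aldehyde 21. Corey–Fuchs dibromo-olefination (CBr4, PPh3, CH2Cl2, 0 °C) gives [(1Z)-6,6-dibromo-2-methylhexa-1,5-dien-1-yl]trimethylsilane F1. Palladium-catalysed Negishi monomethylation (MeZnCl, PdCl2[(2-Ph2PC6H4)2O] cat., THF, 0 °C → rt) replaces only the less hindered bromine trans to the chain and gives [(1Z,5Z)-6-bromo-2-methylhepta-1,5-dien-1-yl]trimethylsilane F2. Bromine–lithium exchange (t-BuLi, Et2O, −78 °C) then gives the same alkenyllithium 27, where the route is rejoined in step 15.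

**Step 20 (ten-membered Nozaki–Hiyama–Kishi closure).** Medium-ring strain can favour oligomers or reduction of the iodide. The fallback sets out from aldehyde 32 and closes the ring by an anionic acylation instead. Pinnick oxidation (NaClO2, NaH2PO4, 2-methylbut-2-ene, t-BuOH/H2O) gives (2R,3R,5Z,9Z)-3-[(tert-butyldimethylsilyl)oxy]-10-iodo-5,9-dimethyl-2-(propan-2-yl)deca-5,9-dienoic acid F3. Amide coupling (MeNHOMe·HCl, EDC·HCl, HOBt, i-Pr2NEt, CH2Cl2, 0 °C) gives the Weinreb amide (2R,3R,5Z,9Z)-3-[(tert-butyldimethylsilyl)oxy]-10-iodo-N-methoxy-N,5,9-trimethyl-2-(propan-2-yl)deca-5,9-dienamide F4. Iodine–lithium exchange at high dilution (t-BuLi 2.1 equiv, THF, −100 °C, 0.002 M) triggers intramolecular attack on the amide; the chelated tetrahedral intermediate prevents over-addition and collapses on work-up to enone 34, where the route is rejoined (steps 20 and 21 are skipped).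

**Step 24 (Evans–Tishchenko with the electron-rich, bulky aryl aldehyde 37).** Hemiacetal formation may be too unfavourable for hydride transfer to the conjugated ketone. The fallback sets out from hydroxy enone 35 and keeps the 1,3-anti delivery but uses a small, reactive aldehyde, then exchanges the ester. Evans–Tishchenko reduction with acetaldehyde (SmI2 cat., THF, −10 °C) gives (1R,3Z,7Z,9R,10S)-9-hydroxy-3,7-dimethyl-10-(propan-2-yl)cyclodeca-3,7-dien-1-yl acetate F5. Silylation of the C6 hydroxyl (TESOTf, 2,6-lutidine, CH2Cl2, −78 °C) gives (1R,3Z,7Z,9R,10R)-3,7-dimethyl-10-(propan-2-yl)-9-[(triethylsilyl)oxy]cyclodeca-3,7-dien-1-yl acetate F6. Reductive removal of the acetate (i-Bu2AlH, CH2Cl2, −78 °C) gives (1R,3Z,7Z,9R,10R)-3,7-dimethyl-10-(propan-2-yl)-9-[(triethylsilyl)oxy]cyclodeca-3,7-dien-1-ol F7. Pinnick oxidation of aldehyde 37 gives 4-[(tert-butyldimethylsilyl)oxy]-3-methoxybenzoic acid F8, which is coupled to F7 (2,4,6-trichlorobenzoyl chloride, Et3N, then DMAP, toluene) to give (1R,3Z,7Z,9R,10R)-3,7-dimethyl-10-(propan-2-yl)-9-[(triethylsilyl)oxy]cyclodeca-3,7-dien-1-yl 4-[(tert-butyldimethylsilyl)oxy]-3-methoxybenzoate F9. Removal of both silyl groups (Bu4NF, AcOH, THF, 0 °C) then gives the target 39 directly.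

## Further compounds

F1 | step 14 | [(1Z)-6,6-dibromo-2-methylhexa-1,5-dien-1-yl]trimethylsilane | C[Si](C)(C)/C=C(C)\CCC=C(Br)Br
F2 | step 14 | [(1Z,5Z)-6-bromo-2-methylhepta-1,5-dien-1-yl]trimethylsilane | C[Si](C)(C)/C=C(C)\CC/C=C(C)\Br
F3 | step 20 | (2R,3R,5Z,9Z)-3-[(tert-butyldimethylsilyl)oxy]-10-iodo-5,9-dimethyl-2-(propan-2-yl)deca-5,9-dienoic acid | OC(=O)[C@H](C(C)C)[C@H](O[Si](C)(C)C(C)(C)C)C/C(C)=C\CC/C(C)=C\I
F4 | step 20 | (2R,3R,5Z,9Z)-3-[(tert-butyldimethylsilyl)oxy]-10-iodo-N-methoxy-N,5,9-trimethyl-2-(propan-2-yl)deca-5,9-dienamide | CON(C)C(=O)[C@H](C(C)C)[C@H](O[Si](C)(C)C(C)(C)C)C/C(C)=C\CC/C(C)=C\I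
F5 | step 24 | (1R,3Z,7Z,9R,10S)-9-hydroxy-3,7-dimethyl-10-(propan-2-yl)cyclodeca-3,7-dien-1-yl acetate | CC(=O)O[C@@H]1C/C(C)=C\CC/C(C)=C\[C@@H](O)[C@@H]1C(C)C
F6 | step 24 | (1R,3Z,7Z,9R,10R)-3,7-dimethyl-10-(propan-2-yl)-9-[(triethylsilyl)oxy]cyclodeca-3,7-dien-1-yl acetate | CC(=O)O[C@@H]1C/C(C)=C\CC/C(C)=C\[C@@H](O[Si](CC)(CC)CC)[C@@H]1C(C)C
F7 | step 24 | (1R,3Z,7Z,9R,10R)-3,7-dimethyl-10-(propan-2-yl)-9-[(triethylsilyl)oxy]cyclodeca-3,7-dien-1-ol | O[C@@H]1C/C(C)=C\CC/C(C)=C\[C@@H](O[Si](CC)(CC)CC)[C@@H]1C(C)C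
F8 | step 24 | 4-[(tert-butyldimethylsilyl)oxy]-3-methoxybenzoic acid | COc1cc(C(=O)O)ccc1O[Si](C)(C)C(C)(C)C
F9 | step 24 | (1R,3Z,7Z,9R,10R)-3,7-dimethyl-10-(propan-2-yl)-9-[(triethylsilyl)oxy]cyclodeca-3,7-dien-1-yl 4-[(tert-butyldimethylsilyl)oxy]-3-methoxybenzoate | COc1cc(C(=O)O[C@@H]2C/C(C)=C\CC/C(C)=C\[C@@H](O[Si](CC)(CC)CC)[C@@H]2C(C)C)ccc1O[Si](C)(C)C(C)(C)C
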